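**One step.** In a one-step world electrophile and nucleophile would simply meet, and in amber the nucleophile would halve in 0.031 s. So your hunch is that amber is over in a moment, but I doubt it.

all flasks: electrophile 0.50 mM; gas 0.046 mM (held); time 3.0 s
- amber: protonated nucleophile 0.900 mM
- grey: protonated nucleophile 1.40 mM
- teal: protonated nucleophile 2.00 mM
    electrophile + nucleophile → acid set free + product (k1 = 44500 /M/s)
    crystals ⇌ product, rate k2*(cs2 - [product]) while solid is left; crystals form when [product] > cs2 (cs2 = 0.29 mM, k2 = 3.67 /s)
    nucleophile + acid set free ⇌ protonated nucleophile, settled at all times (K3 = 5.3 × 10⁵ /M)
    acid set free + free base ⇌ salt of the base (K4 = 4.9 × 10⁷ /M, k4 = 5590 /M/s)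
    gas ⇌ free base, rate k5*(csat - [free base]) (k5 = 38.4 /s, csat = 0.046 mM)
- for product the crystals are counted in
- as a solid, counted per litre of solution: crystals
- at the start none of free base is dissolved
- run time (amber): 3.0 s
1. part of the electrophile that has reacted at the end, amber
2. part of the electrophile that has reacted at the end, grey
3. part of the electrophile that has reacted at the end, teal
4. what raising the concentration of protonated nucleophile from its lowest to its highest value here does to the part of the electrophile that has reacted (changes below 5 percentage points count as none) (no change / it rises / it falls)

**The brake.** No nucleophile is charged as such. Each product uses one nucleophile and frees one acid, and protonated nucleophile frees a second acid in replacing it, so c(acid set free) gains two for each product. The balance holds c(nucleophile) at c(protonated nucleophile) over K3 c(acid set free), so acid chokes its own source. Free base removes acid as a pseudo-first-order loss, with constant k4 csat, and I take c(free base) near csat because gas transfer is faster than uptake by acid, even with c(acid set free) at 0.50 mM.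

**My reckoning.** Setting gain equal to loss gives an acid level of 0.542 mM for amber as charged, and that level sinks as the charges are used. Suppose acid sits at its end level throughout the run. The salt is then k4 csat t times that level, so twice the product is 1.77 times the level. Putting this into the balance gives my stall ratio, c(product, crystals counted) squared over c(electrophile) times c(protonated nucleophile), which at 3.0 s should stand near 0.512, with neither the electrophile charge nor the protonated nucleophile charge in it. Solving for each flask gives 54.3% for amber, 63.6% for grey and 70.5% for teal.

**The forecast.** It gives 52%, 63% and 71%, and says it rises, on the ground that after the first burst “the rate is limited by base supply”. For amber and grey mine lies above it.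

**The simulation.** It gives 52.8%, 63.2% and 71.8%, so it rises, by 19 percentage points.

**The neighbour.** Amber's stall ratio reads 0.468 at the end. A neighbour of amber charged with 1.5 mM of protonated nucleophile keeps the same time and gas, so I hold the ratio at 0.512, which gives 64.9%. That flask gives 64.9%, with 35% of the electrophile still there, and its ratio reads 0.513.

(Its constants belong to no real substance; the flask was simulated.)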